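**Plan**

- Retrosynthesis: the C1–aryl bond is cut first (Friedel–Crafts arylation of a C1-methoxy tetralin with veratrole), then the C6–O and C7–O bonds are traced back to C–B bonds, and ring A is opened at C4a–C8a, C5–C6 and C7–C8 into a 1,7-diyne and diborylacetylene.
- Enabling feature: ring A is a benzene with hydrogen at C5 and C8 and vicinal oxygens at C6 and C7, and the sp3 carbons C1–C4 of ring B form a four-atom tether between two alkynes, so rings B and A can close in one [2+2+2] cocyclisation.
- Forward: the C1–C4 chain with both methoxymethyl arms and a C1 methoxy group is built first (auxiliary alkylation, lactone, trans alkylation, lactol, ethynyl addition, O-methylation). Rings B and A then close together, the two C–B bonds become methoxy groups, and the aryl ring is attached last.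
- Stereochemistry: C3 comes from the oxazolidinone-controlled alkylation. C2 comes from alkylation of the lactone enolate trans to the C3 substituent (this trans lactone relation is the cis C2/C3 relation of ring B). C1 comes from attack of veratrole on the planar benzylic cation on the face opposite both arms.

Key step: step 9

Remark: the oxygen-bearing carbon that becomes C1 is formed in step 6 as a mixture of both epimers and is carried as such in 12, 13, 19, 20 and 21 (no descriptor there); it becomes planar in step 12, so both epimers give the same product.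

**Route**

Step 1
Reactants: 1 (S)-4-benzyloxazolidin-2-one; 2 pent-4-ynoic acid
Product: 4 (S)-4-benzyl-3-(pent-4-ynoyl)oxazolidin-2-one, via pent-4-ynoic pivalic anhydride 3 (not isolated)
Conditions: t-BuCOCl, Et3N, THF, –20 °C; then LiCl, 1, –20 °C → rt
Reagents that add atoms: none
Why: N-acylation of an Evans oxazolidinone through the mixed pivalic anhydride, with LiCl and Et3N making the carbamate nitrogen nucleophilic enough; no stereocentre is formed.

Step 2
Reactants: 4 (S)-4-benzyl-3-(pent-4-ynoyl)oxazolidin-2-one; 5 tert-butyl bromoacetate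
Product: 6 tert-butyl (3R)-3-{[(4S)-4-benzyl-2-oxo-1,3-oxazolidin-3-yl]carbonyl}hex-5-ynoate
Conditions: NaN(SiMe3)2, THF, –78 °C; then 5, –78 → –40 °C
Reagents that add atoms: none
Why: Evans asymmetric alkylation, in which the chelated Z sodium enolate is attacked by the bromoacetate on the face opposite the benzyl group of the (S)-auxiliary, setting the new centre (later C3) as R; the imide C–H is far more acidic than the acetylenic C–H.

Step 3
Reactants: 6 tert-butyl (3R)-3-{[(4S)-4-benzyl-2-oxo-1,3-oxazolidin-3-yl]carbonyl}hex-5-ynoate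
Product: 8 (4R)-4-(prop-2-yn-1-yl)oxolan-2-one, via tert-butyl (3R)-3-(hydroxymethyl)hex-5-ynoate 7 (not isolated)
Conditions: LiBH4, MeOH (1 equiv), THF, 0 °C; then TFA (cat.), CH2Cl2, rt
Reagents that add atoms: none
Why: reductive removal of the auxiliary, in which LiBH4 reduces the activated imide carbonyl but not the tert-butyl ester, followed by acid-catalysed lactonisation with loss of 2-methylpropene; the stereocentre is not touched.

Step 4
Reactants: 8 (4R)-4-(prop-2-yn-1-yl)oxolan-2-one
Product: 9 (3S,4R)-3-(methoxymethyl)-4-(prop-2-yn-1-yl)oxolan-2-one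
Conditions: LiN(SiMe3)2, THF, –78 °C; then MeOCH2Cl, –78 → –40 °C
Reagents that add atoms: chloromethyl methyl ether, COCCl
Why: alkylation of a lactone enolate, in which the electrophile enters on the face opposite the neighbouring propargyl group, giving the 3,4-trans lactone and setting the new centre (later C2) as S; the bulky amide base should enolise the lactone faster than it metalates the alkyne.

Step 5
Reactants: 9 (3S,4R)-3-(methoxymethyl)-4-(prop-2-yn-1-yl)oxolan-2-one
Product: 10 (3S,4R)-3-(methoxymethyl)-4-(prop-2-yn-1-yl)oxolan-2-ol (lactol, both anomers)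
Conditions: i-Bu2AlH (1.1 equiv), CH2Cl2, –78 °C
Reagents that add atoms: none
Why: half-reduction of a lactone to the lactol by i-Bu2AlH, whose tetrahedral aluminate is stable at –78 °C; the alkyne and the two ring stereocentres are unaffected.

Step 6
Reactants: 10 (3S,4R)-3-(methoxymethyl)-4-(prop-2-yn-1-yl)oxolan-2-ol; 11 ethynylmagnesium bromide
Product: 12 (4S,5R)-5-(hydroxymethyl)-4-(methoxymethyl)octa-1,7-diyn-3-ol (both C3 epimers)
Conditions: HC≡CMgBr (3 equiv), THF, 0 °C → rt
Reagents that add atoms: none
Why: Grignard addition to the open hydroxy-aldehyde form of the lactol (the first equivalent deprotonates the OH group) gives the propargylic alcohol; the new carbinol centre forms as an epimeric mixture, which is harmless (see remark).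

Step 7
Reactants: 12 (4S,5R)-5-(hydroxymethyl)-4-(methoxymethyl)octa-1,7-diyn-3-ol
Product: 13 (4S,5R)-3-methoxy-4,5-bis(methoxymethyl)octa-1,7-diyne (both C3 epimers)
Conditions: NaH, MeI, THF, 0 °C → rt
Reagents that add atoms: iodomethane, CI
Why: Williamson ether synthesis on both alkoxides at 0 °C, where NaH should not metalate the terminal alkynes at a competitive rate; no stereocentre is changed.

Step 8
Reactants: 14 trichloroethylene; 15 2-isopropoxy-4,4,5,5-tetramethyl-1,3,2-dioxaborolane
Product: 18 bis(pinacolatoboryl)acetylene, via dilithioacetylene 16 (not isolated), via dilithium ethyne-1,2-diylbis(isopropoxy pinacolato borate) 17 (not isolated)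
Conditions: n-BuLi (3 equiv), Et2O, –78 °C → rt; 15 (2 equiv), –78 °C; HCl in Et2O, –78 °C → rt
Reagents that add atoms: none
Why: borylation of an organolithium with a borate ester, in which trichloroethylene and n-BuLi give dilithioacetylene by elimination and chlorine–lithium exchange, each acetylide carbon adds to the isopropoxyborolane, and HCl expels propan-2-ol from the ate complex.

Step 9
Reactants: 13 (4S,5R)-3-methoxy-4,5-bis(methoxymethyl)octa-1,7-diyne; 18 bis(pinacolatoboryl)acetylene
Product: 19 (2S,3R)-1-methoxy-2,3-bis(methoxymethyl)-6,7-bis(4,4,5,5-tetramethyl-1,3,2-dioxaborolan-2-yl)-1,2,3,4-tetrahydronaphthalene (both C1 epimers)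
Conditions: CpCo(CO)2 (15 mol %), 18 (3 equiv), toluene, reflux, hν (visible lamp); 13 added by syringe pump over 10 h
Reagents that add atoms: none
Why: CpCo(CO)2 (monovalent cobalt) loses CO under heat and light, and the CpCo fragment binds the two alkyne units of 13 and couples them oxidatively to a cobaltacyclopentadiene (trivalent cobalt), which forms C4a–C8a and closes ring B as a six-membered carbocycle by tether-controlled intramolecular metallacycle formation. Coordination and insertion of the diborylalkyne 18, followed by reductive elimination, forms C5–C6 and C7–C8 and closes ring A as the benzene, releasing CpCo. The closest known reaction type is the CpCo-catalysed cocyclisation of α,ω-diynes with bis(trimethylsilyl)acetylene and with alkynylboronates to fused arenes. No stereocentre is created; C2 and C3 lie on the tether away from the reacting carbons and the methoxy-bearing C1 is not touched. The selectivity needed is chemoselectivity for cross-cocyclisation over oligomerisation of the diyne: slow addition keeps 13 dilute while 18, too hindered to trimerise with itself, is in excess, and the symmetric alkyne removes any regiochemical question and places the two boryl groups exactly at C6 and C7.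

Step 10
Reactants: 19 (2S,3R)-1-methoxy-2,3-bis(methoxymethyl)-6,7-bis(4,4,5,5-tetramethyl-1,3,2-dioxaborolan-2-yl)-1,2,3,4-tetrahydronaphthalene
Product: 20 (2S,3R)-1-methoxy-2,3-bis(methoxymethyl)-1,2,3,4-tetrahydronaphthalene-6,7-diol (tetralin numbering kept; both C1 epimers)
Conditions: 30% aq. H2O2, NaOH, THF, 0 °C, argon; then Na2S2O3, NH4Cl
Reagents that add atoms: hydrogen peroxide, OO
Why: oxidation of arylboronates, in which hydroperoxide adds to boron and the aryl group migrates from boron to oxygen at the same ring carbon, so the hydroxyl groups appear exactly at C6 and C7; the alkyl ethers are inert and the cold, brief, oxygen-free treatment should protect the catechol.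

Step 11
Reactants: 20 (2S,3R)-1-methoxy-2,3-bis(methoxymethyl)-1,2,3,4-tetrahydronaphthalene-6,7-diol
Product: 21 (2S,3R)-1,6,7-trimethoxy-2,3-bis(methoxymethyl)-1,2,3,4-tetrahydronaphthalene (both C1 epimers)
Conditions: MeI, K2CO3, acetone, 40 °C, argon
Reagents that add atoms: iodomethane, CI
Why: Williamson methylation of the two phenols under mild carbonate conditions; the alkyl and benzylic ethers are inert and no stereocentre is involved.

Step 12
Reactants: 21 (2S,3R)-1,6,7-trimethoxy-2,3-bis(methoxymethyl)-1,2,3,4-tetrahydronaphthalene; 22 veratrole (1,2-dimethoxybenzene)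
Product: 23 (1R,2S,3R)-1-(3,4-dimethoxyphenyl)-6,7-dimethoxy-2,3-bis(methoxymethyl)-1,2,3,4-tetrahydronaphthalene
Conditions: BF3·OEt2, veratrole (10 equiv), CH2Cl2, –40 → 0 °C
Reagents that add atoms: none
Why: Friedel–Crafts alkylation, in which BF3 ionises the C1 methoxy group to a benzylic cation stabilised by the para C6 methoxy group (both C1 epimers converge on it) and veratrole attacks through its position para to a methoxy group on the face opposite the two cis arms at C2 and C3, setting C1 as R with the aryl group trans to the C2 arm.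

**Compound list**

1 | (S)-4-benzyloxazolidin-2-one | O=C1N[C@@H](Cc2ccccc2)CO1 | starting material
2 | pent-4-ynoic acid | C#CCCC(=O)O | starting material
3 | pent-4-ynoic pivalic anhydride | C#CCCC(=O)OC(=O)C(C)(C)C | intermediate
4 | (S)-4-benzyl-3-(pent-4-ynoyl)oxazolidin-2-one | C#CCCC(=O)N1[C@@H](Cc2ccccc2)COC1=O | intermediate
5 | tert-butyl bromoacetate | CC(C)(C)OC(=O)CBr | starting material
6 | tert-butyl (3R)-3-{[(4S)-4-benzyl-2-oxo-1,3-oxazolidin-3-yl]carbonyl}hex-5-ynoate | C#CC[C@H](CC(=O)OC(C)(C)C)C(=O)N1[C@@H](Cc2ccccc2)COC1=O | intermediate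
7 | tert-butyl (3R)-3-(hydroxymethyl)hex-5-ynoate | C#CC[C@H](CC(=O)OC(C)(C)C)CO | intermediate
8 | (4R)-4-(prop-2-yn-1-yl)oxolan-2-one | C#CC[C@@H]1CC(=O)OC1 | intermediate
9 | (3S,4R)-3-(methoxymethyl)-4-(prop-2-yn-1-yl)oxolan-2-one | COC[C@H]1C(=O)OC[C@@H]1CC#C | intermediate
10 | (3S,4R)-3-(methoxymethyl)-4-(prop-2-yn-1-yl)oxolan-2-ol (both anomers) | COC[C@H]1C(O)OC[C@@H]1CC#C | intermediate
11 | ethynylmagnesium bromide | C#C[Mg]Br | starting material
12 | (4S,5R)-5-(hydroxymethyl)-4-(methoxymethyl)octa-1,7-diyn-3-ol (both C3 epimers) | C#CC(O)[C@H](COC)[C@H](CO)CC#C | intermediate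
13 | (4S,5R)-3-methoxy-4,5-bis(methoxymethyl)octa-1,7-diyne (both C3 epimers) | C#CC(OC)[C@H](COC)[C@H](COC)CC#C | intermediate
14 | trichloroethylene | ClC=C(Cl)Cl | starting material
15 | 2-isopropoxy-4,4,5,5-tetramethyl-1,3,2-dioxaborolane | CC(C)OB1OC(C)(C)C(C)(C)O1 | starting material
16 | dilithioacetylene | [Li]C#C[Li] | intermediate
17 | dilithium ethyne-1,2-diylbis(isopropoxy pinacolato borate) | [Li+].[Li+].CC(C)O[B-]1(OC(C)(C)C(C)(C)O1)C#C[B-]1(OC(C)C)OC(C)(C)C(C)(C)O1 | intermediate
18 | bis(pinacolatoboryl)acetylene | CC1(C)OB(C#CB2OC(C)(C)C(C)(C)O2)OC1(C)C | intermediate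
19 | (2S,3R)-1-methoxy-2,3-bis(methoxymethyl)-6,7-bis(4,4,5,5-tetramethyl-1,3,2-dioxaborolan-2-yl)-1,2,3,4-tetrahydronaphthalene (both C1 epimers) | COC[C@@H]1Cc2cc(B3OC(C)(C)C(C)(C)O3)c(B3OC(C)(C)C(C)(C)O3)cc2C(OC)[C@@H]1COC | intermediate
20 | (2S,3R)-1-methoxy-2,3-bis(methoxymethyl)-1,2,3,4-tetrahydronaphthalene-6,7-diol (both C1 epimers) | COC[C@@H]1Cc2cc(O)c(O)cc2C(OC)[C@@H]1COC | intermediate
21 | (2S,3R)-1,6,7-trimethoxy-2,3-bis(methoxymethyl)-1,2,3,4-tetrahydronaphthalene (both C1 epimers) | COC[C@@H]1Cc2cc(OC)c(OC)cc2C(OC)[C@@H]1COC | intermediate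
22 | veratrole (1,2-dimethoxybenzene) | COc1ccccc1OC | starting material
23 | (1R,2S,3R)-1-(3,4-dimethoxyphenyl)-6,7-dimethoxy-2,3-bis(methoxymethyl)-1,2,3,4-tetrahydronaphthalene | COC[C@@H]1Cc2cc(OC)c(OC)cc2[C@@H](c2ccc(OC)c(OC)c2)[C@@H]1COC | target

**Step count**

Total: 12 steps. Longest linear sequence: 11 steps (steps 1–7 and 9–12); step 8 is a one-step side branch.

**Steps most likely to fail**

Step 9 (cocyclisation). The two terminal alkyne units of 13 may react with further molecules of 13 faster than the hindered, electron-poor diborylalkyne enters the cobaltacycle, so that oligomers form and the catalyst is consumed. The fallback lets silicon replace boron as the placeholder for the ring A oxygens. It sets out from 13: slow addition of 13 to CpCo(CO)2 in refluxing bis(trimethylsilyl)acetylene under irradiation should give (2S,3R)-1-methoxy-2,3-bis(methoxymethyl)-6,7-bis(trimethylsilyl)-1,2,3,4-tetrahydronaphthalene F1. Ipso-iododesilylation with ICl in CH2Cl2 at 0 °C should then give (2S,3R)-6,7-diiodo-1-methoxy-2,3-bis(methoxymethyl)-1,2,3,4-tetrahydronaphthalene F2. Ullmann-type methoxylation (CuI, NaOMe, MeOH/DMF, 110 °C) turns both C–I bonds into methoxy groups, and the route is rejoined at 21.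

Step 12 (arylation). The C1 cation may lose the C2 proton and be re-protonated, which would scramble C2, or it may be captured with insufficient facial selectivity or by a second tetralin molecule. The fallback makes the C1–aryl bond through a C1 radical and an arylnickel species instead of a cation and an arene. It sets out from 21: brief hydrolysis (aqueous HCl, THF, where water traps the cation at once) gives (2S,3R)-6,7-dimethoxy-2,3-bis(methoxymethyl)-1,2,3,4-tetrahydronaphthalen-1-ol F3. Nickel-catalysed reductive cross-electrophile coupling of this benzylic alcohol with 4-bromoveratrole (NiCl2(dme), 4,4'-di-tert-butyl-2,2'-bipyridine, TiCl4, 2,6-lutidine, Mn, THF) then follows. In it, trivalent titanium formed from TiCl4 and Mn cleaves the C1–O bond homolytically, and the arylnickel intermediate should capture the planar C1 radical on the face opposite the arms, leading directly to 23.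

Step 4 (lactone alkylation). The hard chloromethyl ether may alkylate the enolate on oxygen, the acetylenic C–H may be metalated and alkylated, or base may eliminate methanol from the product. The fallback introduces the arm carbon by an aldol reaction and methylates its oxygen later together with the others. It sets out from 8: the lithium enolate and monomeric formaldehyde should give (3S,4R)-3-(hydroxymethyl)-4-(prop-2-yn-1-yl)oxolan-2-one F4, trans for the same reason as in step 4. Reduction with i-Bu2AlH gives (3S,4R)-3-(hydroxymethyl)-4-(prop-2-yn-1-yl)oxolan-2-ol F5, and excess HC≡CMgBr gives (4S,5R)-4,5-bis(hydroxymethyl)octa-1,7-diyn-3-ol F6. Threefold O-methylation (NaH, MeI, THF) rejoins the route at 13.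

**Further compounds**

F1 | step 9 | (2S,3R)-1-methoxy-2,3-bis(methoxymethyl)-6,7-bis(trimethylsilyl)-1,2,3,4-tetrahydronaphthalene (both C1 epimers) | COC[C@@H]1Cc2cc([Si](C)(C)C)c([Si](C)(C)C)cc2C(OC)[C@@H]1COC
F2 | step 9 | (2S,3R)-6,7-diiodo-1-methoxy-2,3-bis(methoxymethyl)-1,2,3,4-tetrahydronaphthalene (both C1 epimers) | COC[C@@H]1Cc2cc(I)c(I)cc2C(OC)[C@@H]1COC
F3 | step 12 | (2S,3R)-6,7-dimethoxy-2,3-bis(methoxymethyl)-1,2,3,4-tetrahydronaphthalen-1-ol (both C1 epimers) | COC[C@@H]1Cc2cc(OC)c(OC)cc2C(O)[C@@H]1COC
F4 | step 4 | (3S,4R)-3-(hydroxymethyl)-4-(prop-2-yn-1-yl)oxolan-2-one | OC[C@H]1C(=O)OC[C@@H]1CC#C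
F5 | step 4 | (3S,4R)-3-(hydroxymethyl)-4-(prop-2-yn-1-yl)oxolan-2-ol (both anomers) | OC[C@H]1C(O)OC[C@@H]1CC#C
F6 | step 4 | (4S,5R)-4,5-bis(hydroxymethyl)octa-1,7-diyn-3-ol (both C3 epimers) | C#CC(O)[C@H](CO)[C@H](CO)CC#C
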